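**Plan**
1. Retrosynthesis: remove the MOM ether from O5, then cut ring C at ring A twice, at C4–C4a and at O1–C8a. This leaves an aryne of ring A (C4a≡C8a) and the chain O1–C2–C3–C4 as an (S)-β-hydroxy Weinreb amide.
2. Enabling feature: ring A carries the ether oxygen O1 (on C8a) and the acyl carbon C4 (on C4a) on neighbouring carbons, with the C5 oxygen beside C4a and the prenylated C8 beside C8a. An ortho-oxygenated aryl ketone is what an aryne leaves after taking up an alkoxide and an acyl group.
3. Forward: fragment 1 (chiral amide 4) from 2′,4′,6′-trimethoxyacetophenone in three steps. Fragment 2 (silyl triflate 16) from 5-methoxyresorcinol in four steps; one carbamate directs two ortho-metalations in a single flask (TMS at C4a, prenyl at C8).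
4. Union: the alkoxide of 4 adds to C8a of the aryne and the C4a anion closes ring C on the amide carbonyl (C4–C4a). MOM removal ends the route.
5. Stereochemistry: C2 (S) is set by the asymmetric transfer hydrogenation in step 2. Its C–O bond is never broken afterwards, and C4 stays masked as a tetrahedral adduct through the basic key step.

Key step: step 8

Assumption: the sense of hydride delivery in step 2 is assigned by analogy with acetophenone-type ketones, for which the (S,S)-TsDPEN ligand gives the (S)-carbinol; the enantiomeric ligand is the remedy if the twisted aryl group inverts it.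

**Step 1**
Reactants: 1 2′,4′,6′-trimethoxyacetophenone
Product: 2 methyl 3-oxo-3-(2,4,6-trimethoxyphenyl)propanoate
Conditions: NaH (2.5 equiv), (MeO)2CO (5 equiv), THF, reflux; then AcOH, 0 °C
Reagents that add atoms: dimethyl carbonate, COC(=O)OC
Why: Claisen-type C-acylation of the methyl ketone sodium enolate by dimethyl carbonate, driven by deprotonation of the β-keto ester formed.

**Step 2**
Reactants: 2 methyl 3-oxo-3-(2,4,6-trimethoxyphenyl)propanoate
Product: 3 methyl (3S)-3-hydroxy-3-(2,4,6-trimethoxyphenyl)propanoate
Conditions: RuCl[(S,S)-TsDPEN](p-cymene) (1 mol %), HCO2Na (5 equiv), H2O/MeOH 1:1, 40 °C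
Reagents that add atoms: none
Why: Noyori–Ikariya asymmetric transfer hydrogenation, in which the Ru–H/N–H pair of the (S,S)-ligand delivers hydride to the ketone face that places the aryl group against the η6-arene, which should give the (S)-carbinol, while the near-neutral formate medium spares the acid-labile trimethoxybenzylic alcohol.

**Step 3**
Reactants: 3 methyl (3S)-3-hydroxy-3-(2,4,6-trimethoxyphenyl)propanoate
Product: 4 (3S)-3-hydroxy-N-methoxy-N-methyl-3-(2,4,6-trimethoxyphenyl)propanamide
Conditions: MeNHOMe·HCl (3 equiv), i-PrMgCl (7 equiv), THF, −20 → 0 °C; aq. NH4Cl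
Reagents that add atoms: N,O-dimethylhydroxylamine hydrochloride, CNOC.Cl
Why: Weinreb amidation of the ester by the magnesium amide of MeNHOMe, with the carbinol held as its magnesium alkoxide so that the stereocentre is not touched.

**Step 4**
Reactants: 5 5-methoxyresorcinol
Product: 6 3-methoxy-5-(methoxymethoxy)phenol
Conditions: MOMCl (1.0 equiv), i-Pr2NEt (1.2 equiv), CH2Cl2, 0 °C → rt; chromatography, diol recovered
Reagents that add atoms: chloromethyl methyl ether, COCCl
Why: Williamson-type O-alkylation of a symmetric diol, where one equivalent of MOMCl should give the mono-ether as the main component of a statistical mixture.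

**Step 5**
Reactants: 6 3-methoxy-5-(methoxymethoxy)phenol
Product: 7 3-methoxy-5-(methoxymethoxy)phenyl N-isopropylcarbamate
Conditions: i-PrNCO (1.5 equiv), Et3N (0.2 equiv), CH2Cl2, rt
Reagents that add atoms: isopropyl isocyanate, CC(C)N=C=O
Why: base-catalysed addition of the phenol to the isocyanate gives the N-monoalkyl carbamate, a strong ortho-director that can later be removed under mild base.

**Step 6**
Reactants: 7 3-methoxy-5-(methoxymethoxy)phenyl N-isopropylcarbamate
Product: 14 3-methoxy-5-(methoxymethoxy)-2-(3-methylbut-2-en-1-yl)-6-(trimethylsilyl)phenyl N-isopropylcarbamate, via N-silyl carbamate 8 (not isolated), via aryllithium 9 (not isolated), via N-silyl C-silyl carbamate 10 (not isolated), via second aryllithium 11 (not isolated), via arylcopper 12 (not isolated), via N-silyl prenyl carbamate 13 (not isolated)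
Conditions: TMSOTf (1.05 equiv), TMEDA (3.2 equiv), Et2O, 0 °C → rt; n-BuLi (2.1 equiv), −78 °C; TMSCl (1.0 equiv), −78 → −30 °C; n-BuLi (1.2 equiv), −78 °C; CuBr·SMe2 (1.3 equiv), −78 °C; prenyl bromide (1.6 equiv), −78 °C → rt; aq. NH4Cl/NH3
Reagents that add atoms: chlorotrimethylsilane, C[Si](C)(C)Cl; prenyl bromide (1-bromo-3-methylbut-2-ene), CC(C)=CCBr
Why: two directed ortho-metalations of the carbamate in one flask after in-situ N-silylation, in which the first lithiation should go to the carbon between the carbamate oxygen and the OMOM group (the stronger cooperative pair, OMOM outranking OMe) and is capped by exactly one equivalent of TMSCl, the N-silyl C-silyl carbamate 10 is kept in solution and lithiated again at the only free position ortho to the carbamate (between it and OMe), and Li→Cu exchange followed by SN2 allylic substitution at the unhindered CH2 of prenyl bromide installs the linear prenyl group before aqueous work-up cleaves the N–Si bond.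

**Step 7**
Reactants: 14 3-methoxy-5-(methoxymethoxy)-2-(3-methylbut-2-en-1-yl)-6-(trimethylsilyl)phenyl N-isopropylcarbamate
Product: 16 3-methoxy-5-(methoxymethoxy)-2-(3-methylbut-2-en-1-yl)-6-(trimethylsilyl)phenyl trifluoromethanesulfonate, via phenoxide 15 (not isolated)
Conditions: DBU (1.5 equiv), Et2NH (1.2 equiv), MeCN, 40 °C; then PhNTf2 (1.5 equiv), rt
Reagents that add atoms: N-phenylbis(trifluoromethanesulfonimide), FC(F)(F)S(=O)(=O)N(c1ccccc1)S(=O)(=O)C(F)(F)F
Why: E1cB cleavage of the N–H carbamate by DBU (isopropyl isocyanate trapped by Et2NH) and O-triflation of the phenoxide in the same pot, the established one-pot route from ortho-silyl carbamates to ortho-silylaryl triflates.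

**Step 8**
Reactants: 4 (3S)-3-hydroxy-N-methoxy-N-methyl-3-(2,4,6-trimethoxyphenyl)propanamide (1.3 equiv); 16 3-methoxy-5-(methoxymethoxy)-2-(3-methylbut-2-en-1-yl)-6-(trimethylsilyl)phenyl trifluoromethanesulfonate
Product: 21 (2S)-7-methoxy-5-(methoxymethoxy)-8-(3-methylbut-2-en-1-yl)-2-(2,4,6-trimethoxyphenyl)chroman-4-one, via sodium alkoxide 17 (not isolated), via aryne 18 (not isolated), via aryl anion 19 (not isolated), via tetrahedral adduct 20 (not isolated)
Conditions: 4, NaH (1.3 equiv), THF, 0 °C; then 16, KF (3 equiv), 18-crown-6 (3 equiv), THF, 0 °C → rt; pH 7 phosphate buffer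
Reagents that add atoms: none
Why: Proposed new method: fluoride removes the silyl group at C4a of 16 and triflate leaves from C8a to give aryne 18, alkoxide 17 adds through oxygen to C8a, and the C4a carbanion 19 attacks the tethered N-methoxy-N-methylamide carbonyl to form the C4–C4a bond, the chelated tetrahedral adduct 20 releasing the ketone only on neutral work-up. The closest known reaction types are the annulation of arynes with ortho-hydroxyaryl esters to xanthones (phenoxide addition, then intramolecular acylation of the aryl anion) and the Parham cyclization of ortho-lithiated aryl ethers onto tethered Weinreb amides; an aliphatic β-hydroxy amide as the four-atom partner is the untested extension. Ring C closes by 6-exo-trig attack of the aryl anion on the amide carbonyl. No new stereocentre is formed: C2 comes from 4 with its C–O bond untouched, and because C4 stays sp3 until work-up, C3 cannot enolise and the retro-oxa-Michael opening that racemises flavanones in base is blocked (an ester would release methoxide beside the free ketone). The step needs oxygen at C8a and the acyl group at C4a: the C5 OMOM oxygen beside the triple bond withdraws σ-density in the ring plane, so the developing charge sits at C4a next to it and the nucleophile enters at the distal carbon C8a, as is usual for 3-alkoxyarynes, while the C8 prenyl group on the other side opposes this only sterically. Pre-forming the alkoxide with NaH leaves no O–H to protonate 19 before it cyclises.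

**Step 9**
Reactants: 21 (2S)-7-methoxy-5-(methoxymethoxy)-8-(3-methylbut-2-en-1-yl)-2-(2,4,6-trimethoxyphenyl)chroman-4-one
Product: 23 (2S)-5-hydroxy-7-methoxy-8-(3-methylbut-2-en-1-yl)-2-(2,4,6-trimethoxyphenyl)chroman-4-one, via silyl ether 22 (not isolated)
Conditions: TMSOTf (2 equiv), 2,2′-bipyridyl (3 equiv), MeCN, 0 °C → rt; then H2O
Reagents that add atoms: none
Why: the bipyridyl-buffered silyl triflate exchanges the aromatic MOM acetal for a TMS ether that water cleaves, a known mild acetal deprotection chosen because protic acid could ionise the C2–O1 bond next to the 2,4,6-trimethoxyphenyl ring, so C2 should keep its configuration.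

**Compound list**
1 | 2′,4′,6′-trimethoxyacetophenone | CC(=O)c1c(OC)cc(OC)cc1OC | starting material
2 | methyl 3-oxo-3-(2,4,6-trimethoxyphenyl)propanoate | COC(=O)CC(=O)c1c(OC)cc(OC)cc1OC | intermediate
3 | methyl (3S)-3-hydroxy-3-(2,4,6-trimethoxyphenyl)propanoate | COC(=O)C[C@H](O)c1c(OC)cc(OC)cc1OC | intermediate
4 | (3S)-3-hydroxy-N-methoxy-N-methyl-3-(2,4,6-trimethoxyphenyl)propanamide | CON(C)C(=O)C[C@H](O)c1c(OC)cc(OC)cc1OC | intermediate
5 | 5-methoxyresorcinol (5-methoxybenzene-1,3-diol) | COc1cc(O)cc(O)c1 | starting material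
6 | 3-methoxy-5-(methoxymethoxy)phenol | COCOc1cc(O)cc(OC)c1 | intermediate
7 | 3-methoxy-5-(methoxymethoxy)phenyl N-isopropylcarbamate | COCOc1cc(OC)cc(OC(=O)NC(C)C)c1 | intermediate
8 | 3-methoxy-5-(methoxymethoxy)phenyl N-isopropyl-N-(trimethylsilyl)carbamate, formed in situ | COCOc1cc(OC)cc(OC(=O)N(C(C)C)[Si](C)(C)C)c1 | intermediate
9 | aryllithium of 8, lithium on the ring carbon between the carbamate oxygen and OMOM, formed in situ | COCOc1cc(OC)cc(OC(=O)N(C(C)C)[Si](C)(C)C)c1[Li] | intermediate
10 | 5-methoxy-3-(methoxymethoxy)-2-(trimethylsilyl)phenyl N-isopropyl-N-(trimethylsilyl)carbamate, formed in situ | COCOc1cc(OC)cc(OC(=O)N(C(C)C)[Si](C)(C)C)c1[Si](C)(C)C | intermediate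
11 | aryllithium of 10, lithium on the ring carbon between the carbamate oxygen and OMe, formed in situ | COCOc1cc(OC)c([Li])c(OC(=O)N(C(C)C)[Si](C)(C)C)c1[Si](C)(C)C | intermediate
12 | arylcopper corresponding to 11, formed in situ | COCOc1cc(OC)c([Cu])c(OC(=O)N(C(C)C)[Si](C)(C)C)c1[Si](C)(C)C | intermediate
13 | 3-methoxy-5-(methoxymethoxy)-2-(3-methylbut-2-en-1-yl)-6-(trimethylsilyl)phenyl N-isopropyl-N-(trimethylsilyl)carbamate, formed in situ | COCOc1cc(OC)c(CC=C(C)C)c(OC(=O)N(C(C)C)[Si](C)(C)C)c1[Si](C)(C)C | intermediate
14 | 3-methoxy-5-(methoxymethoxy)-2-(3-methylbut-2-en-1-yl)-6-(trimethylsilyl)phenyl N-isopropylcarbamate | COCOc1cc(OC)c(CC=C(C)C)c(OC(=O)NC(C)C)c1[Si](C)(C)C | intermediate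
15 | DBU-H 3-methoxy-5-(methoxymethoxy)-2-(3-methylbut-2-en-1-yl)-6-(trimethylsilyl)phenolate, formed in situ | COCOc1cc(OC)c(CC=C(C)C)c([O-])c1[Si](C)(C)C.C1CCC2=[NH+]CCCN2CC1 | intermediate
16 | 3-methoxy-5-(methoxymethoxy)-2-(3-methylbut-2-en-1-yl)-6-(trimethylsilyl)phenyl trifluoromethanesulfonate | COCOc1cc(OC)c(CC=C(C)C)c(OS(=O)(=O)C(F)(F)F)c1[Si](C)(C)C | intermediate
17 | sodium (1S)-3-[methoxy(methyl)amino]-3-oxo-1-(2,4,6-trimethoxyphenyl)propan-1-olate, formed in situ | CON(C)C(=O)C[C@H]([O-])c1c(OC)cc(OC)cc1OC.[Na+] | intermediate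
18 | 5-methoxy-3-(methoxymethoxy)-6-(3-methylbut-2-en-1-yl)-1,2-didehydrobenzene (aryne C4a≡C8a), formed in situ | COCOC1=CC(OC)=C(CC=C(C)C)C#C1 | intermediate
19 | aryl anion from O-arylation of 17 at C8a, carbanion at C4a between the OMOM and ether oxygens, shown as sodium salt, formed in situ | CON(C)C(=O)C[C@H](Oc1c(CC=C(C)C)c(OC)cc(OCOC)[c-]1)c1c(OC)cc(OC)cc1OC.[Na+] | intermediate
20 | sodium (2S)-4-[methoxy(methyl)amino]-7-methoxy-5-(methoxymethoxy)-8-(3-methylbut-2-en-1-yl)-2-(2,4,6-trimethoxyphenyl)chroman-4-olate, C4 unassigned, formed in situ | COc1cc(OC)c([C@@H]2CC([O-])(N(C)OC)c3c(OCOC)cc(OC)c(CC=C(C)C)c3O2)c(OC)c1.[Na+] | intermediate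
21 | (2S)-7-methoxy-5-(methoxymethoxy)-8-(3-methylbut-2-en-1-yl)-2-(2,4,6-trimethoxyphenyl)chroman-4-one | COc1cc(OC)c([C@@H]2CC(=O)c3c(OCOC)cc(OC)c(CC=C(C)C)c3O2)c(OC)c1 | intermediate
22 | (2S)-7-methoxy-8-(3-methylbut-2-en-1-yl)-2-(2,4,6-trimethoxyphenyl)-5-(trimethylsilyloxy)chroman-4-one, formed in situ | COc1cc(OC)c([C@@H]2CC(=O)c3c(O[Si](C)(C)C)cc(OC)c(CC=C(C)C)c3O2)c(OC)c1 | intermediate
23 | (2S)-5-hydroxy-7-methoxy-8-(3-methylbut-2-en-1-yl)-2-(2,4,6-trimethoxyphenyl)chroman-4-one | COc1cc(OC)c([C@@H]2CC(=O)c3c(O)cc(OC)c(CC=C(C)C)c3O2)c(OC)c1 | target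

**Totals**
Total steps: 9. Longest linear sequence: 6 steps (5 → 6 → 7 → 14 → 16 → 21 → 23).

**Steps most likely to fail, and fallbacks**

1. Step 8 (Proposed new method). What may go wrong: proton transfer to aryl anion 19 (from trace water or from C3–H) before it acylates; retro-aldol fragmentation of alkoxide 17; addition of the alkoxide at C4a instead of C8a; or early collapse of the tetrahedral adduct followed by base-mediated opening of ring C. The fallback uses known chemistry and sets out from 16. The same aryne 18 is generated (CsF, THF, 125 °C, sealed tube) in the presence of commercial (E)-3-(2,4,6-trimethoxyphenyl)prop-2-enoic acid. This is the carboxylic acid C–O insertion of arynes, a known route to ortho-hydroxyaryl ketones and 4-chromanones: the carboxylate adds at C8a, the C4a anion attacks the aryl ester carbonyl, and the acyl group moves from O to C. The product should be the 2′-hydroxychalcone (E)-1-[2-hydroxy-4-methoxy-6-(methoxymethoxy)-3-(3-methylbut-2-en-1-yl)phenyl]-3-(2,4,6-trimethoxyphenyl)prop-2-en-1-one F1. Oxa-Michael closure (NaOAc, EtOH, reflux) should then give racemic 7-methoxy-5-(methoxymethoxy)-8-(3-methylbut-2-en-1-yl)-2-(2,4,6-trimethoxyphenyl)chroman-4-one F2. Preparative chromatography on a chiral stationary phase separates the (S)-enantiomer, and the route is rejoined at 21. In this fallback the stereocentre comes from resolution and fragment 1 is not needed.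

2. Step 6. What may go wrong: incomplete capture of the first aryllithium before the second metalation, so that the prenyl group enters at the wrong ortho position; consumption of the second charge of n-BuLi by leftover TMSCl; or SN2′ attack of the arylcopper, which would give the 1,1-dimethylallyl isomer. The fallback sets out from 7, separates the two metalations and builds the prenyl group by a different carbon–carbon bond formation. Only the first stage of step 6 is run (TMSOTf, TMEDA, Et2O; n-BuLi, −78 °C; TMSCl), and aqueous NH4Cl work-up hydrolyses the N–Si bond of 10 to give 5-methoxy-3-(methoxymethoxy)-2-(trimethylsilyl)phenyl N-isopropylcarbamate F3, which is purified. Renewed in-situ N-silylation and lithiation (through 10 and 11), Li→Cu exchange (through 12) and quench with allyl bromide, for which SN2 and SN2′ attack give the same product, lead to 3-methoxy-5-(methoxymethoxy)-2-(prop-2-en-1-yl)-6-(trimethylsilyl)phenyl N-isopropyl-N-(trimethylsilyl)carbamate F4, which stays in the flask. Aqueous work-up then gives 3-methoxy-5-(methoxymethoxy)-2-(prop-2-en-1-yl)-6-(trimethylsilyl)phenyl N-isopropylcarbamate F5. Olefin cross-metathesis of F5 with excess 2-methylbut-2-ene (second-generation Grubbs catalyst RuCl2(=CHPh)(PCy3)(H2IMes), CH2Cl2, 40 °C) converts the allyl group into the prenyl group, and the route is rejoined at 14.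

3. Step 2. What may go wrong: slow hydride transfer to a twisted, electron-rich, di-ortho-substituted aryl ketone, and poor or inverted facial discrimination because the aryl ring cannot lie against the arene ligand. The fallback sets out from 2 and moves the origin of chirality from catalysis to resolution. NaBH4 (MeOH, 0 °C) reduces 2 to racemic methyl 3-hydroxy-3-(2,4,6-trimethoxyphenyl)propanoate F6. The conditions of step 3 convert it into racemic 3-hydroxy-N-methoxy-N-methyl-3-(2,4,6-trimethoxyphenyl)propanamide F7. Preparative supercritical-fluid chromatography on a chiral stationary phase then delivers the (S)-enantiomer, and the route is rejoined at 4.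

**Further compounds**
F1 | step 8 | (E)-1-[2-hydroxy-4-methoxy-6-(methoxymethoxy)-3-(3-methylbut-2-en-1-yl)phenyl]-3-(2,4,6-trimethoxyphenyl)prop-2-en-1-one | COCOc1cc(OC)c(CC=C(C)C)c(O)c1C(=O)/C=C/c1c(OC)cc(OC)cc1OC
F2 | step 8 | racemic 7-methoxy-5-(methoxymethoxy)-8-(3-methylbut-2-en-1-yl)-2-(2,4,6-trimethoxyphenyl)chroman-4-one | COCOc1cc(OC)c(CC=C(C)C)c2OC(CC(=O)c12)c1c(OC)cc(OC)cc1OC
F3 | step 6 | 5-methoxy-3-(methoxymethoxy)-2-(trimethylsilyl)phenyl N-isopropylcarbamate | COCOc1cc(OC)cc(OC(=O)NC(C)C)c1[Si](C)(C)C
F4 | step 6 | 3-methoxy-5-(methoxymethoxy)-2-(prop-2-en-1-yl)-6-(trimethylsilyl)phenyl N-isopropyl-N-(trimethylsilyl)carbamate | COCOc1cc(OC)c(CC=C)c(OC(=O)N(C(C)C)[Si](C)(C)C)c1[Si](C)(C)C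
F5 | step 6 | 3-methoxy-5-(methoxymethoxy)-2-(prop-2-en-1-yl)-6-(trimethylsilyl)phenyl N-isopropylcarbamate | COCOc1cc(OC)c(CC=C)c(OC(=O)NC(C)C)c1[Si](C)(C)C
F6 | step 2 | racemic methyl 3-hydroxy-3-(2,4,6-trimethoxyphenyl)propanoate | COC(=O)CC(O)c1c(OC)cc(OC)cc1OC
F7 | step 2 | racemic 3-hydroxy-N-methoxy-N-methyl-3-(2,4,6-trimethoxyphenyl)propanamide | CON(C)C(=O)CC(O)c1c(OC)cc(OC)cc1OC
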